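**Strategy**

Everything rests on cutting the trimethylcyclohexadienone ring (ring D) into a two-carbon unit, its C(OMe) carbon with the adjacent CMe2 carbon, and the four-carbon chain C(Me)–C(=O)–CH=C(OH). The first has the substitution and oxidation pattern of dimethylketene dimethyl acetal; the second is a vinylketene stored as a 2-silyl-3-ethoxy-4-methylcyclobutenone. In one flask the cyclobutenone opens, the acetal adds to the ketene carbon, the zwitterion closes ring D, and acid expels methanol and the temporary silyl group, so the methyl enol ether is placed by connectivity. The free dione CH of ring D then takes isobutyraldehyde and C-8 of (2S)-strobopinin (ring A) in a catalyst-controlled Friedel–Crafts Michael addition.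

Key step: step 3

Remark: (2S)-pinocembrin (chiral pool) and (ethoxyethynyl)trimethylsilane are taken as catalogue compounds; the sense of induction of the chiral phosphoric acid in step 10 cannot be predicted with confidence and is to be fixed by a screen of both antipodes, the C-1′ epimers being diastereomers in any case.

**Route**

Step 1
Reactants: 1 propanoyl chloride; 2 (ethoxyethynyl)trimethylsilane
Product: 4 3-ethoxy-4-methyl-2-(trimethylsilyl)cyclobut-2-en-1-one (racemic), via methylketene 3 (not isolated)
Conditions: Et3N (1.5 equiv), slow addition of 1 (1.5 equiv), Et2O, 0 °C → rt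
Reagents that add atoms: none
Why: Triethylamine dehydrochlorinates 1 to methylketene, which undergoes the thermal [2+2] cycloaddition of ketenes with electron-rich alkynes; the ketene carbonyl carbon bonds to the silicon-bearing alkyne carbon (the nucleophilic terminus of the ynol ether, reinforced by β-silicon stabilisation of the charge developing on the alkoxy carbon), which places OEt at C-3, SiMe3 at C-2 and methyl at C-4, whose racemic stereocentre is lost in step 3.

Step 2
Reactants: 5 1,1,1-trimethoxy-2-methylpropane (trimethyl orthoisobutyrate)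
Product: 6 1,1-dimethoxy-2-methylprop-1-ene (dimethylketene dimethyl acetal)
Conditions: Me3SiOTf (1.1 equiv), iPr2NEt (1.3 equiv), CH2Cl2, 0 °C → rt; distillation
Reagents that add atoms: none
Why: Me3SiOTf abstracts methoxide from the ortho ester to give a dimethoxycarbenium ion that the hindered amine deprotonates at the α-carbon, the silyl-triflate-mediated elimination of alcohol from acetals and ortho esters.

Step 3
Reactants: 4 3-ethoxy-4-methyl-2-(trimethylsilyl)cyclobut-2-en-1-one; 6 1,1-dimethoxy-2-methylprop-1-ene
Product: 10 3-ethoxy-5-methoxy-4,6,6-trimethylcyclohexa-2,4-dien-1-one, via silylvinylketene 7 (not isolated), via zwitterion 8 (not isolated), via ketal 9 (not isolated)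
Conditions: 6 (3 equiv), toluene, 110 °C, sealed tube; then removal of excess 6, CF3CO2H (3 equiv), CH2Cl2, 0 °C, same flask
Reagents that add atoms: none
Why: Proposed new method: heating opens 4 by conrotatory 4π-electrocyclic ring opening to the silylvinylketene 7, the nucleophilic CMe2 carbon of ketene acetal 6 adds to the ketene carbon (first new C–C bond) to give zwitterion 8, and the γ-carbon of its dienolate (the enol-ether CHMe terminus) attacks the dimethoxycarbenium carbon (second new C–C bond) to give ketal 9; the closest known reaction types are the [4+1] annulation of (trialkylsilyl)vinylketenes with carbenoid nucleophiles and their benzannulation with lithium ynolates, in which a nucleophile adds to the ketene carbon anti to silicon and the dienolate then closes a ring, together with the [2+2] cycloaddition of ketenes with ketene acetals, but a ketene O,O-acetal has not been shown as the two-carbon partner of a six-ring-forming vinylketene annulation. Ring D closes in a stepwise polar, formally [4+2] manner, the second bond by 6-(enolendo)-exo-trig attack of the dienolate on the carbenium ion. The temporary Me3Si group secures this periselectivity: it stabilises 7 against dimerisation, disfavours collapse of 8 at the α-carbon to a four-membered ring (which would need a quaternary C–Si centre between two fully substituted carbons), and steers 6 to the side anti to silicon so that the new CMe2–C(OMe)2 arm lies cis to the alkenyl arm, while reversibility of the addition lets a wrongly configured zwitterion return to 7 and 6. CF3CO2H then ionises the ketal and removes the hydrogen at C-4, which turns the new single bond into the C(OMe)=C(Me) double bond, and protodesilylates C-2 by ipso protonation (alkoxy- and β-silyl-stabilised cation). No stereocentre is created, since the CHMe centres of 4 and 9 end up sp2. The regiochemistry (CMe2 to the former ketene carbon, acetal carbon to the CHMe terminus) follows from the polarity of both partners, and the methyl enol ether sits next to CMe2 by connectivity because that carbon enters at the ortho-ester oxidation level and loses exactly one MeOH.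

Step 4
Reactants: 10 3-ethoxy-5-methoxy-4,6,6-trimethylcyclohexa-2,4-dien-1-one
Product: 11 3-hydroxy-5-methoxy-4,4,6-trimethylcyclohexa-2,5-dien-1-one
Conditions: NaOH (1 M aq, 2 equiv), THF, rt; then HCl (1 M) to pH 2, 0 °C
Reagents that add atoms: sodium hydroxide (aqueous), [Na+].[OH-]
Why: Vinylogous ester saponification by conjugate addition–elimination of hydroxide at C-3 (a β-carbon flanked by a CH), whereas the methoxy-bearing C-5 is a δ-carbon shielded on both faces by the adjacent gem-dimethyl group and should keep its methoxy group, and the vinylogous acid anion formed resists further attack.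

Step 5
Reactants: 11 3-hydroxy-5-methoxy-4,4,6-trimethylcyclohexa-2,5-dien-1-one; 12 2-methylpropanal
Product: 14 5-methoxy-4,6,6-trimethyl-2-(2-methylpropylidene)cyclohex-4-ene-1,3-dione (E/Z mixture), via Mannich base 13 (not isolated)
Conditions: piperidine (1.1 equiv), 12 (1.5 equiv), CH2Cl2, rt; then HCl (1 M aq), 0 °C; used crude
Reagents that add atoms: none
Why: Knoevenagel condensation run through a Mannich base: the iminium ion from 12 and piperidine is attacked by the nucleophilic C-2 of the vinylogous acid 11 (the only ring carbon carrying hydrogen) and acid then eliminates piperidine, a protocol that keeps a second molecule of 11 from adding to 14; the double-bond geometry is of no consequence.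

Step 6
Reactants: 15 (2S)-pinocembrin [(2S)-5,7-dihydroxy-2-phenyl-2,3-dihydro-4H-chromen-4-one]
Product: 16 (2S)-5-hydroxy-7-(methoxymethoxy)-2-phenyl-2,3-dihydro-4H-chromen-4-one
Conditions: MOMCl (1.1 equiv), iPr2NEt (1.5 equiv), CH2Cl2, 0 °C
Reagents that add atoms: chloromethyl methyl ether, COCCl
Why: O-alkylation of the more acidic, non-chelated 7-OH, the 5-OH being hydrogen-bonded to the C-4 carbonyl; the mild amine base at 0 °C does not open ring C, so C-2 stays S.

Step 7
Reactants: 16 (2S)-5-hydroxy-7-(methoxymethoxy)-2-phenyl-2,3-dihydro-4H-chromen-4-one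
Product: 17 (2S)-5-hydroxy-6-iodo-7-(methoxymethoxy)-2-phenyl-2,3-dihydro-4H-chromen-4-one
Conditions: NIS (1.05 equiv), DMF, rt, dark
Reagents that add atoms: N-iodosuccinimide, O=C1CCC(=O)N1I
Why: Electrophilic aromatic iodination under neutral conditions, which for 5-hydroxy-7-alkoxy flavonoids goes ortho to the free chelated 5-OH (C-6) and leaves C-8 free for the final C–C bond; the site is to be confirmed by HMBC.

Step 8
Reactants: 17 (2S)-5-hydroxy-6-iodo-7-(methoxymethoxy)-2-phenyl-2,3-dihydro-4H-chromen-4-one
Product: 18 (2S)-5-hydroxy-7-(methoxymethoxy)-6-methyl-2-phenyl-2,3-dihydro-4H-chromen-4-one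
Conditions: SnMe4 (3 equiv), Pd(PPh3)4 (5 mol %), CuI (10 mol %), DMF, 80 °C
Reagents that add atoms: tetramethylstannane, C[Sn](C)(C)C
Why: Stille cross-coupling of the aryl iodide (oxidative addition to zerovalent palladium, methyl transfer from tin, reductive elimination) under neutral conditions, which avoids base-induced chalcone opening that would scramble C-2 and exchange C-6 with C-8.

Step 9
Reactants: 18 (2S)-5-hydroxy-7-(methoxymethoxy)-6-methyl-2-phenyl-2,3-dihydro-4H-chromen-4-one
Product: 19 (2S)-strobopinin [(2S)-5,7-dihydroxy-6-methyl-2-phenyl-2,3-dihydro-4H-chromen-4-one]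
Conditions: HCl (3 M aq)/MeOH, 50 °C
Reagents that add atoms: none
Why: Acid-catalysed methanolysis of the MOM acetal; flavanones are configurationally stable in dilute acid, so C-2 is untouched.

Step 10
Reactants: 14 5-methoxy-4,6,6-trimethyl-2-(2-methylpropylidene)cyclohex-4-ene-1,3-dione; 19 (2S)-strobopinin
Product: 20 (2S)-5,7-dihydroxy-8-[(1R)-1-(2-hydroxy-4-methoxy-3,3,5-trimethyl-6-oxocyclohexa-1,4-dien-1-yl)-2-methylpropyl]-6-methyl-2-phenyl-2,3-dihydro-4H-chromen-4-one (target)
Conditions: 3,3′-bis(2,4,6-triisopropylphenyl)-1,1′-binaphthyl-2,2′-diyl hydrogen phosphate (TRIP, 10 mol %; the enantiomer that leads to the 1′R epimer), 14 (1.2 equiv), 4 Å molecular sieves, CH2Cl2, −20 °C; chromatography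
Reagents that add atoms: none
Why: Brønsted-acid-catalysed Friedel–Crafts-type Michael addition, the bond-forming event of the biomimetic assembly of triketone–phloroglucinol adducts: C-8 is the only free nucleophilic carbon of ring A, the chiral phosphate binds the 7-OH and a dione carbonyl of 14 and so decides which face of the alkylidene carbon is attacked (C-1′ to be set as R), C-2 (S) is not touched, and because C-2 is fixed the minor C-1′ epimer is a diastereomer that is removed by chromatography.

**Compound list**

1 | propanoyl chloride | CCC(=O)Cl | starting material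
2 | (ethoxyethynyl)trimethylsilane | CCOC#C[Si](C)(C)C | starting material
3 | methylketene (prop-1-en-1-one) | CC=C=O | intermediate (not isolated)
4 | 3-ethoxy-4-methyl-2-(trimethylsilyl)cyclobut-2-en-1-one, racemic | CCOC1=C([Si](C)(C)C)C(=O)C1C | intermediate
5 | 1,1,1-trimethoxy-2-methylpropane (trimethyl orthoisobutyrate) | CC(C)C(OC)(OC)OC | starting material
6 | 1,1-dimethoxy-2-methylprop-1-ene | COC(OC)=C(C)C | intermediate
7 | (3Z)-3-ethoxy-2-(trimethylsilyl)penta-1,3-dien-1-one (silylvinylketene; Z expected from outward rotation of the methyl group) | C/C=C(OCC)/C(=C=O)[Si](C)(C)C | intermediate (not isolated)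
8 | zwitterion: dimethoxycarbenium ion joined through CMe2 to the oxygen-bearing carbon of the (Z)-configured 3-ethoxy-2-silyl dienolate (C–C bond between the ketene carbon of 7 and the CMe2 carbon of 6) | [O-]/C(=C(\[Si](C)(C)C)/C(OCC)=C/C)C(C)(C)C(OC)=[O+]C | intermediate (not isolated)
9 | 3-ethoxy-5,5-dimethoxy-4,6,6-trimethyl-2-(trimethylsilyl)cyclohex-2-en-1-one, racemic | CCOC1=C([Si](C)(C)C)C(=O)C(C)(C)C(OC)(OC)C1C | intermediate (not isolated)
10 | 3-ethoxy-5-methoxy-4,6,6-trimethylcyclohexa-2,4-dien-1-one | CCOC1=CC(=O)C(C)(C)C(OC)=C1C | intermediate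
11 | 3-hydroxy-5-methoxy-4,4,6-trimethylcyclohexa-2,5-dien-1-one | COC1=C(C)C(=O)C=C(O)C1(C)C | intermediate
12 | 2-methylpropanal (isobutyraldehyde) | CC(C)C=O | starting material
13 | Mannich base: 3-hydroxy-5-methoxy-4,4,6-trimethyl-2-[2-methyl-1-(piperidin-1-yl)propyl]cyclohexa-2,5-dien-1-one, racemic | COC1=C(C)C(=O)C(C(C(C)C)N2CCCCC2)=C(O)C1(C)C | intermediate (not isolated)
14 | 5-methoxy-4,6,6-trimethyl-2-(2-methylpropylidene)cyclohex-4-ene-1,3-dione, E/Z mixture | COC1=C(C)C(=O)C(=CC(C)C)C(=O)C1(C)C | intermediate
15 | (2S)-pinocembrin | c1c(O)cc(O)c2c1O[C@H](c1ccccc1)CC2=O | starting material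
16 | (2S)-5-hydroxy-7-(methoxymethoxy)-2-phenyl-2,3-dihydro-4H-chromen-4-one | c1c(OCOC)cc(O)c2c1O[C@H](c1ccccc1)CC2=O | intermediate
17 | (2S)-5-hydroxy-6-iodo-7-(methoxymethoxy)-2-phenyl-2,3-dihydro-4H-chromen-4-one | c1c(OCOC)c(I)c(O)c2c1O[C@H](c1ccccc1)CC2=O | intermediate
18 | (2S)-5-hydroxy-7-(methoxymethoxy)-6-methyl-2-phenyl-2,3-dihydro-4H-chromen-4-one | c1c(OCOC)c(C)c(O)c2c1O[C@H](c1ccccc1)CC2=O | intermediate
19 | (2S)-strobopinin, (2S)-5,7-dihydroxy-6-methyl-2-phenyl-2,3-dihydro-4H-chromen-4-one | c1c(O)c(C)c(O)c2c1O[C@H](c1ccccc1)CC2=O | intermediate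
20 | (2S)-5,7-dihydroxy-8-[(1R)-1-(2-hydroxy-4-methoxy-3,3,5-trimethyl-6-oxocyclohexa-1,4-dien-1-yl)-2-methylpropyl]-6-methyl-2-phenyl-2,3-dihydro-4H-chromen-4-one | COC1=C(C)C(=O)C([C@@H](c2c(O)c(C)c(O)c3c2O[C@H](c2ccccc2)CC3=O)C(C)C)=C(O)C1(C)C | target

**Count and risks**

Total step count: 10. Longest linear sequence: 5 steps (1 → 3 → 4 → 5 → 10; the flavanone branch 6 → 7 → 8 → 9 → 10 is equally long).

Steps most likely to fail:

Step 3 (proposed new method). The bimolecular addition of the hindered ketene acetal may be outrun by decay or dimerisation of the vinylketene, or the zwitterion may collapse by proton transfer or O-closure instead of six-ring closure. The fallback uses known chemistry, builds ring D without the annulation and methylates last; it sets out from 12 and 19 and rejoins the route at 20. Commercial 2,4,6-trihydroxyacetophenone is C-methylated three times (MeI, NaOMe, MeOH) to 2-acetyl-3,5-dihydroxy-4,4,6-trimethylcyclohexa-2,5-dien-1-one F1, whose acetyl group is removed by hot aqueous HCl (retro-Claisen deacylation) to give 3,5-dihydroxy-4,4,6-trimethylcyclohexa-2,5-dien-1-one F2. Proline-catalysed Knoevenagel condensation of F2 with 12 should give 5-hydroxy-4,6,6-trimethyl-2-(2-methylpropylidene)cyclohex-4-ene-1,3-dione F3, and the chiral-acid-catalysed addition of 19 (as in step 10) should give the O-desmethyl adduct (2S)-8-[(1R)-1-(2,4-dihydroxy-3,3,5-trimethyl-6-oxocyclohexa-1,4-dien-1-yl)-2-methylpropyl]-5,7-dihydroxy-6-methyl-2-phenyl-2,3-dihydro-4H-chromen-4-one F4. One equivalent of Me3SiCHN2 in toluene/MeOH is then expected to methylate the least hindered enol oxygen, the one between CMe2 and CMe (the other enol is flanked by the bulky side chain, and the phenols are less acidic), to give 20. The regioselectivity of this last methylation is the weak point of the fallback.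

Step 10. Facial selectivity at the alkylidene carbon may be poor, or the C-1′ centre may erode by retro-Michael/Michael equilibration. The fallback replaces catalyst control by separation and recycling; it sets out from 14 and 19 and rejoins at 20. An achiral promoter (diphenyl hydrogen phosphate, CH2Cl2, rt) should give both C-1′ epimers, 20 and (2S)-5,7-dihydroxy-8-[(1S)-1-(2-hydroxy-4-methoxy-3,3,5-trimethyl-6-oxocyclohexa-1,4-dien-1-yl)-2-methylpropyl]-6-methyl-2-phenyl-2,3-dihydro-4H-chromen-4-one F5. These are diastereomers and are separated by preparative HPLC; F5 is returned to the same acid at 40 °C, where retro-Michael/Michael equilibration regenerates the mixture, and is recycled.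

Step 1. Self-dimerisation of the aldoketene may outrun its cycloaddition with the hindered silyl ynol ether. The fallback uses a halo ketene and a reductive dechlorination; it sets out from 2 and rejoins at 4. 2-Chloropropanoyl chloride and Et3N give chloro(methyl)ketene F6 (not isolated), a more electrophilic and slower-dimerising [2+2] partner, which with 2 should give 4-chloro-3-ethoxy-4-methyl-2-(trimethylsilyl)cyclobut-2-en-1-one F7. Zinc dust in AcOH/EtOH with TMEDA then removes the chlorine to give 4.

**Further compounds**

F1 | step 3 | 2-acetyl-3,5-dihydroxy-4,4,6-trimethylcyclohexa-2,5-dien-1-one | CC(=O)C1=C(O)C(C)(C)C(O)=C(C)C1=O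
F2 | step 3 | 3,5-dihydroxy-4,4,6-trimethylcyclohexa-2,5-dien-1-one | OC1=CC(=O)C(C)=C(O)C1(C)C
F3 | step 3 | 5-hydroxy-4,6,6-trimethyl-2-(2-methylpropylidene)cyclohex-4-ene-1,3-dione | CC(C)C=C1C(=O)C(C)=C(O)C(C)(C)C1=O
F4 | step 3 | (2S)-8-[(1R)-1-(2,4-dihydroxy-3,3,5-trimethyl-6-oxocyclohexa-1,4-dien-1-yl)-2-methylpropyl]-5,7-dihydroxy-6-methyl-2-phenyl-2,3-dihydro-4H-chromen-4-one | OC1=C(C)C(=O)C([C@@H](c2c(O)c(C)c(O)c3c2O[C@H](c2ccccc2)CC3=O)C(C)C)=C(O)C1(C)C
F5 | step 10 | (2S)-5,7-dihydroxy-8-[(1S)-1-(2-hydroxy-4-methoxy-3,3,5-trimethyl-6-oxocyclohexa-1,4-dien-1-yl)-2-methylpropyl]-6-methyl-2-phenyl-2,3-dihydro-4H-chromen-4-one | COC1=C(C)C(=O)C([C@H](c2c(O)c(C)c(O)c3c2O[C@H](c2ccccc2)CC3=O)C(C)C)=C(O)C1(C)C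
F6 | step 1 | chloro(methyl)ketene (2-chloroprop-1-en-1-one) | CC(Cl)=C=O
F7 | step 1 | 4-chloro-3-ethoxy-4-methyl-2-(trimethylsilyl)cyclobut-2-en-1-one | CCOC1=C([Si](C)(C)C)C(=O)C1(C)Cl
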